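**Retrosynthetic overview**
1. Target ⇐ its tri-O-benzyl ether (hydrogenolysis). The cyclohexanone ring of the tetralone is the only ring built, and it is closed last by intramolecular Friedel–Crafts acylation of an (S)-4,4-diarylbutanoic acid.
2. The acid ⇐ an (S,E)-4,4-diarylbut-2-enal dimethyl acetal (diimide reduction, acetal hydrolysis, Pinnick oxidation).
3. The diarylmethine stereocentre ⇐ copper-mediated anti-SN2′ arylation (1,3-chirality transfer) of an (R)-allylic picolinate with a naphthyl cuprate.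
4. The (R)-carbinol ⇐ ketoreductase reduction of an achiral (E)-enone, made by Claisen–Schmidt condensation of 2,5-bis(benzyloxy)benzaldehyde with 1,1-dimethoxyacetone.
5. The naphthyl bromide ⇐ naphthalene-1,5-diol: OBn/OAc differentiation steers bromination para to OBn, then OAc → OMe. Both aromatic ring systems are purchased.

Assumption: the target stereocentre (tetralone C4) is S by CIP (C4a > naphthyl C1′ > C3 > H), and a ketoreductase of the required facial selectivity is picked from a commercial screening panel.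

**Route**

Step 1
Reactants: 1 naphthalene-1,5-diol
Product: 2 5-(benzyloxy)naphthalen-1-ol
Conditions: BnBr (0.9 equiv), K2CO3, acetone, reflux; chromatography (recovered 1 recycled)
Reagents that add atoms: benzyl bromide, BrCc1ccccc1
Why: Williamson ether synthesis; with the halide limiting, the symmetric diol is mono-alkylated statistically and the mono-ether is separated from diol and bis-ether.

Step 2
Reactants: 2 5-(benzyloxy)naphthalen-1-ol
Product: 3 5-(benzyloxy)naphthalen-1-yl acetate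
Conditions: Ac2O, pyridine, DMAP (cat.), CH2Cl2, rt
Reagents that add atoms: acetic anhydride, CC(=O)OC(C)=O
Why: DMAP-catalysed O-acylation, which makes the acetoxy-bearing ring the less electron-rich one for the following bromination.

Step 3
Reactants: 3 5-(benzyloxy)naphthalen-1-yl acetate
Product: 4 5-(benzyloxy)-8-bromonaphthalen-1-yl acetate (Br para to OBn, peri to OAc)
Conditions: NBS (1.05 equiv), MeCN, 0 °C → rt, dark
Reagents that add atoms: N-bromosuccinimide, O=C1CCC(=O)N1Br
Why: Electrophilic aromatic bromination goes to the alkoxy-activated ring at the α-position para to OBn (as for 1-alkoxynaphthalenes), the acetoxy ring being deactivated, so the regiochemistry is fixed electronically.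

Step 4
Reactants: 4 5-(benzyloxy)-8-bromonaphthalen-1-yl acetate
Product: 5 5-(benzyloxy)-8-bromonaphthalen-1-ol
Conditions: K2CO3 (0.2 equiv), MeOH/THF, rt
Reagents that add atoms: none
Why: Base-catalysed methanolysis (transesterification) of the aryl acetate, which leaves the aryl bromide and benzyl ether untouched.

Step 5
Reactants: 5 5-(benzyloxy)-8-bromonaphthalen-1-ol
Product: 6 4-(benzyloxy)-1-bromo-8-methoxynaphthalene
Conditions: MeI, K2CO3, DMF, rt
Reagents that add atoms: iodomethane, CI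
Why: Williamson O-methylation of the naphthoxide places the methyl ether peri to bromine and the benzyl ether para to it.

Step 6
Reactants: 7 2,5-dihydroxybenzaldehyde
Product: 8 2,5-bis(benzyloxy)benzaldehyde
Conditions: BnBr (2.4 equiv), K2CO3, DMF, 60 °C
Reagents that add atoms: benzyl bromide, BrCc1ccccc1
Why: Double Williamson etherification; warm DMF is used because the 2-OH is hydrogen-bonded to the aldehyde.

Step 7
Reactants: 8 2,5-bis(benzyloxy)benzaldehyde; 9 1,1-dimethoxypropan-2-one
Product: 10 (3E)-4-[2,5-bis(benzyloxy)phenyl]-1,1-dimethoxybut-3-en-2-one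
Conditions: NaOH (aq, 0.5 equiv), MeOH, 0 °C → rt
Reagents that add atoms: none
Why: Claisen–Schmidt (crossed aldol) condensation; only the methyl side of 9 can condense and dehydrate, and E1cB elimination gives the (E)-enone.

Step 8
Reactants: 10 (3E)-4-[2,5-bis(benzyloxy)phenyl]-1,1-dimethoxybut-3-en-2-one
Product: 11 (2R,3E)-4-[2,5-bis(benzyloxy)phenyl]-1,1-dimethoxybut-3-en-2-ol
Conditions: ketoreductase (KRED, NADPH-dependent alcohol dehydrogenase), NADP+ (cat.), i-PrOH (15% v/v), KPi buffer pH 7.0, DMSO (5%), 30 °C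
Reagents that add atoms: none
Why: Ketoreductase-catalysed asymmetric 1,2-reduction of the enone carbonyl (cofactor recycled by i-PrOH) delivers hydride to the si face (O > CH(OMe)2 > CH=CHAr) and sets the first stereocentre as the (R)-carbinol in high ee without touching the C=C.

Step 9
Reactants: 11 (2R,3E)-4-[2,5-bis(benzyloxy)phenyl]-1,1-dimethoxybut-3-en-2-ol
Product: 12 (2R,3E)-4-[2,5-bis(benzyloxy)phenyl]-1,1-dimethoxybut-3-en-2-yl pyridine-2-carboxylate
Conditions: picolinic acid, DCC, DMAP (cat.), CH2Cl2, 0 °C → rt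
Reagents that add atoms: picolinic acid, OC(=O)c1ccccn1
Why: Steglich esterification acylates oxygen only, so the carbinol configuration is retained and a chelating leaving group is installed.

Step 10
Reactants: 6 4-(benzyloxy)-1-bromo-8-methoxynaphthalene; 12 (2R,3E)-4-[2,5-bis(benzyloxy)phenyl]-1,1-dimethoxybut-3-en-2-yl pyridine-2-carboxylate
Product: 15 4-(benzyloxy)-1-{(1S,2E)-1-[2,5-bis(benzyloxy)phenyl]-4,4-dimethoxybut-2-en-1-yl}-8-methoxynaphthalene, via [4-(benzyloxy)-8-methoxynaphthalen-1-yl]magnesium bromide 13 (not isolated), via bromomagnesium bis[4-(benzyloxy)-8-methoxynaphthalen-1-yl]cuprate(I) 14 (not isolated)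
Conditions: 6 (2.4 equiv), Mg, LiCl, THF, 25–40 °C; CuBr·SMe2 (1.2 equiv), −40 °C; then 12, −40 → 0 °C; aq NH4Cl/NH3
Reagents that add atoms: none
Why: Copper-mediated anti-SN2′ allylic substitution of the Mg-chelated picolinate: the aryl adds to the γ-carbon anti to the C–O bond in the H-eclipsed conformer, so the (R)-carbinol chirality is transferred 1,3 to the (S)-diarylmethine with formation of the (E)-alkene, the adjacent acetal suppressing ionisation (SN1).

Step 11
Reactants: 15 4-(benzyloxy)-1-{(1S,2E)-1-[2,5-bis(benzyloxy)phenyl]-4,4-dimethoxybut-2-en-1-yl}-8-methoxynaphthalene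
Product: 16 4-(benzyloxy)-1-{(1S)-1-[2,5-bis(benzyloxy)phenyl]-4,4-dimethoxybutyl}-8-methoxynaphthalene
Conditions: 2-nitrobenzenesulfonylhydrazide (NBSH, excess, portionwise), Et3N, CH2Cl2, rt
Reagents that add atoms: none
Why: Diimide reduction (concerted syn H2 transfer) saturates the C=C without double-bond migration into the diarylmethine (no racemisation), without benzyl-ether hydrogenolysis, and under basic conditions that keep the acetal.

Step 12
Reactants: 16 4-(benzyloxy)-1-{(1S)-1-[2,5-bis(benzyloxy)phenyl]-4,4-dimethoxybutyl}-8-methoxynaphthalene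
Product: 17 (4S)-4-[2,5-bis(benzyloxy)phenyl]-4-[4-(benzyloxy)-8-methoxynaphthalen-1-yl]butanal
Conditions: 0.5 M aq HCl/THF (1:4), rt
Reagents that add atoms: water, O
Why: Acid-catalysed acetal hydrolysis in dilute aqueous medium (water outcompetes arene attack on the oxocarbenium ion); the stereocentre is γ to the carbonyl and cannot epimerise.

Step 13
Reactants: 17 (4S)-4-[2,5-bis(benzyloxy)phenyl]-4-[4-(benzyloxy)-8-methoxynaphthalen-1-yl]butanal
Product: 18 (4S)-4-[2,5-bis(benzyloxy)phenyl]-4-[4-(benzyloxy)-8-methoxynaphthalen-1-yl]butanoic acid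
Conditions: NaClO2, NaH2PO4, 2-methylbut-2-ene (excess), t-BuOH/THF/H2O, 0 °C → rt
Reagents that add atoms: sodium chlorite, [Na+].[O-]Cl=O
Why: Pinnick oxidation converts the aldehyde to the acid while the alkene scavenger traps HOCl and protects the electron-rich arenes from chlorination.

Step 14
Reactants: 18 (4S)-4-[2,5-bis(benzyloxy)phenyl]-4-[4-(benzyloxy)-8-methoxynaphthalen-1-yl]butanoic acid
Product: 20 (4S)-5,8-bis(benzyloxy)-4-[4-(benzyloxy)-8-methoxynaphthalen-1-yl]-3,4-dihydronaphthalen-1(2H)-one, via (4S)-4-[2,5-bis(benzyloxy)phenyl]-4-[4-(benzyloxy)-8-methoxynaphthalen-1-yl]butanoic trifluoroacetic anhydride 19 (not isolated)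
Conditions: TFAA (3 equiv), CH2Cl2, 0 °C → rt
Reagents that add atoms: none
Why: Intramolecular Friedel–Crafts acylation through the mixed anhydride closes the six-membered ring at the phenyl carbon ortho to OBn (activated) in preference to the unactivated naphthalene C2′ (meta to its OBn), under conditions too mild to ionise the benzylic stereocentre.

Step 15
Reactants: 20 (4S)-5,8-bis(benzyloxy)-4-[4-(benzyloxy)-8-methoxynaphthalen-1-yl]-3,4-dihydronaphthalen-1(2H)-one
Product: 21 (4S)-5,8-dihydroxy-4-(4-hydroxy-8-methoxynaphthalen-1-yl)-3,4-dihydronaphthalen-1(2H)-one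
Conditions: H2 (1 atm), 10% Pd/C, EtOAc/MeOH, rt, stopped at 3 equiv uptake; work-up under Ar
Reagents that add atoms: none
Why: Catalytic hydrogenolysis cleaves the three aryl benzyl ethers while the aryl methyl ether, the hydrogen-bonded aryl ketone and the C4–H stereocentre are inert at 1 atm.

**Compound list**
1 | naphthalene-1,5-diol | Oc1cccc2c(O)cccc12 | starting material
2 | 5-(benzyloxy)naphthalen-1-ol | Oc1cccc2c(OCc3ccccc3)cccc12 | intermediate
3 | 5-(benzyloxy)naphthalen-1-yl acetate | CC(=O)Oc1cccc2c(OCc3ccccc3)cccc12 | intermediate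
4 | 5-(benzyloxy)-8-bromonaphthalen-1-yl acetate | CC(=O)Oc1cccc2c(OCc3ccccc3)ccc(Br)c12 | intermediate
5 | 5-(benzyloxy)-8-bromonaphthalen-1-ol | Oc1cccc2c(OCc3ccccc3)ccc(Br)c12 | intermediate
6 | 4-(benzyloxy)-1-bromo-8-methoxynaphthalene | COc1cccc2c(OCc3ccccc3)ccc(Br)c12 | intermediate
7 | 2,5-dihydroxybenzaldehyde | O=Cc1cc(O)ccc1O | starting material
8 | 2,5-bis(benzyloxy)benzaldehyde | O=Cc1cc(OCc2ccccc2)ccc1OCc1ccccc1 | intermediate
9 | 1,1-dimethoxypropan-2-one | COC(OC)C(C)=O | starting material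
10 | (3E)-4-[2,5-bis(benzyloxy)phenyl]-1,1-dimethoxybut-3-en-2-one | COC(OC)C(=O)/C=C/c1cc(OCc2ccccc2)ccc1OCc1ccccc1 | intermediate
11 | (2R,3E)-4-[2,5-bis(benzyloxy)phenyl]-1,1-dimethoxybut-3-en-2-ol | COC(OC)[C@H](O)/C=C/c1cc(OCc2ccccc2)ccc1OCc1ccccc1 | intermediate
12 | (2R,3E)-4-[2,5-bis(benzyloxy)phenyl]-1,1-dimethoxybut-3-en-2-yl pyridine-2-carboxylate | COC(OC)[C@H](OC(=O)c1ccccn1)/C=C/c1cc(OCc2ccccc2)ccc1OCc1ccccc1 | intermediate
13 | [4-(benzyloxy)-8-methoxynaphthalen-1-yl]magnesium bromide | COc1cccc2c(OCc3ccccc3)ccc([Mg]Br)c12 | intermediate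
14 | bromomagnesium bis[4-(benzyloxy)-8-methoxynaphthalen-1-yl]cuprate(I) | COc1cccc2c(OCc3ccccc3)ccc([Cu-]c3ccc(OCc4ccccc4)c4cccc(OC)c34)c12.[Mg+]Br | intermediate
15 | 4-(benzyloxy)-1-{(1S,2E)-1-[2,5-bis(benzyloxy)phenyl]-4,4-dimethoxybut-2-en-1-yl}-8-methoxynaphthalene | COc1cccc2c(OCc3ccccc3)ccc([C@H](/C=C/C(OC)OC)c3cc(OCc4ccccc4)ccc3OCc3ccccc3)c12 | intermediate
16 | 4-(benzyloxy)-1-{(1S)-1-[2,5-bis(benzyloxy)phenyl]-4,4-dimethoxybutyl}-8-methoxynaphthalene | COc1cccc2c(OCc3ccccc3)ccc([C@H](CCC(OC)OC)c3cc(OCc4ccccc4)ccc3OCc3ccccc3)c12 | intermediate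
17 | (4S)-4-[2,5-bis(benzyloxy)phenyl]-4-[4-(benzyloxy)-8-methoxynaphthalen-1-yl]butanal | COc1cccc2c(OCc3ccccc3)ccc([C@H](CCC=O)c3cc(OCc4ccccc4)ccc3OCc3ccccc3)c12 | intermediate
18 | (4S)-4-[2,5-bis(benzyloxy)phenyl]-4-[4-(benzyloxy)-8-methoxynaphthalen-1-yl]butanoic acid | COc1cccc2c(OCc3ccccc3)ccc([C@H](CCC(=O)O)c3cc(OCc4ccccc4)ccc3OCc3ccccc3)c12 | intermediate
19 | (4S)-4-[2,5-bis(benzyloxy)phenyl]-4-[4-(benzyloxy)-8-methoxynaphthalen-1-yl]butanoic trifluoroacetic anhydride | COc1cccc2c(OCc3ccccc3)ccc([C@H](CCC(=O)OC(=O)C(F)(F)F)c3cc(OCc4ccccc4)ccc3OCc3ccccc3)c12 | intermediate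
20 | (4S)-5,8-bis(benzyloxy)-4-[4-(benzyloxy)-8-methoxynaphthalen-1-yl]-3,4-dihydronaphthalen-1(2H)-one | COc1cccc2c(OCc3ccccc3)ccc([C@@H]3CCC(=O)c4c(OCc5ccccc5)ccc(OCc5ccccc5)c43)c12 | intermediate
21 | (4S)-5,8-dihydroxy-4-(4-hydroxy-8-methoxynaphthalen-1-yl)-3,4-dihydronaphthalen-1(2H)-one | COc1cccc2c(O)ccc([C@@H]3CCC(=O)c4c(O)ccc(O)c43)c12 | target

**Totals**
Total step count: 15. Longest linear sequence: 11 steps (1 → 2 → 3 → 4 → 5 → 6 → 15 → 16 → 17 → 18 → 20 → 21).

**Three steps most likely to fail, with fallbacks**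

Step 8 (the bulky, poorly soluble enone 10 may be reduced slowly or with low selectivity by the available ketoreductases). The fallback sets out from aldehyde 8 and comes back at 11; it moves the asymmetric reduction to a slimmer ynone and sets the alkene geometry afterwards. Ohira–Bestmann homologation of 8 (dimethyl (1-diazo-2-oxopropyl)phosphonate, K2CO3, MeOH) gives 1,4-bis(benzyloxy)-2-ethynylbenzene F1. Its lithium acetylide (n-BuLi, THF, −78 °C) is acylated with N-methoxy-N-methyl-2,2-dimethoxyacetamide to 4-[2,5-bis(benzyloxy)phenyl]-1,1-dimethoxybut-3-yn-2-one F2. Noyori transfer hydrogenation (RuCl[(S,S)-TsDPEN](p-cymene), i-PrOH; sense assumed by analogy with alkynyl alkyl ketones and to be checked by Mosher analysis) gives (2R)-4-[2,5-bis(benzyloxy)phenyl]-1,1-dimethoxybut-3-yn-2-ol F3. Red-Al trans-reduction of this propargylic alcohol (THF, 0 °C) gives the (E)-allylic alcohol 11.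

Step 10 (this is the most likely to fail: a peri-substituted arylcuprate must attack a γ-carbon that carries an ortho-alkoxyaryl group, so low conversion, α-attack or eroded chirality transfer are possible). The fallback sets out from enone 10 and bromide 6 and comes back at 15; it replaces the Cu/Grignard anti-SN2′ by a Pd(II)-catalysed syn γ-arylation with a boronic acid. An enantiocomplementary ketoreductase reduces 10 to (2S,3E)-4-[2,5-bis(benzyloxy)phenyl]-1,1-dimethoxybut-3-en-2-ol F4, which is acetylated (Ac2O, pyridine) to (2S,3E)-4-[2,5-bis(benzyloxy)phenyl]-1,1-dimethoxybut-3-en-2-yl acetate F5. Bromide 6 is converted (n-BuLi, THF, −78 °C; B(Oi-Pr)3; aq HCl) into [4-(benzyloxy)-8-methoxynaphthalen-1-yl]boronic acid F6. Pd(OAc)2/1,10-phenanthroline/AgSbF6 (ClCH2CH2Cl, 60 °C) couples F5 and F6 by acetate-directed syn-carbopalladation and syn-β-acetoxy elimination; syn delivery from the (S)-ester gives the same (S,E)-alkene 15.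

Step 14 (risks are competing acylation of the naphthalene, acid-induced loss of benzyl groups, or retro-Friedel–Crafts erosion of the diarylmethine). The fallback sets out from acid 18 and comes back at the target 21; it deprotects first and uses a phenol-directed acylation. Hydrogenolysis of 18 (H2, Pd/C, EtOAc/MeOH) gives (4S)-4-(2,5-dihydroxyphenyl)-4-(4-hydroxy-8-methoxynaphthalen-1-yl)butanoic acid F7. BF3·OEt2 (60–80 °C) then effects intramolecular acylation ortho to the free hydroquinone OH, the most activated position, to give 21 directly.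

**Further compounds**
F1 | step 8 | 1,4-bis(benzyloxy)-2-ethynylbenzene | C#Cc1cc(OCc2ccccc2)ccc1OCc1ccccc1
F2 | step 8 | 4-[2,5-bis(benzyloxy)phenyl]-1,1-dimethoxybut-3-yn-2-one | COC(OC)C(=O)C#Cc1cc(OCc2ccccc2)ccc1OCc1ccccc1
F3 | step 8 | (2R)-4-[2,5-bis(benzyloxy)phenyl]-1,1-dimethoxybut-3-yn-2-ol | COC(OC)[C@H](O)C#Cc1cc(OCc2ccccc2)ccc1OCc1ccccc1
F4 | step 10 | (2S,3E)-4-[2,5-bis(benzyloxy)phenyl]-1,1-dimethoxybut-3-en-2-ol | COC(OC)[C@@H](O)/C=C/c1cc(OCc2ccccc2)ccc1OCc1ccccc1
F5 | step 10 | (2S,3E)-4-[2,5-bis(benzyloxy)phenyl]-1,1-dimethoxybut-3-en-2-yl acetate | COC(OC)[C@@H](OC(C)=O)/C=C/c1cc(OCc2ccccc2)ccc1OCc1ccccc1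
F6 | step 10 | [4-(benzyloxy)-8-methoxynaphthalen-1-yl]boronic acid | COc1cccc2c(OCc3ccccc3)ccc(B(O)O)c12
F7 | step 14 | (4S)-4-(2,5-dihydroxyphenyl)-4-(4-hydroxy-8-methoxynaphthalen-1-yl)butanoic acid | COc1cccc2c(O)ccc([C@H](CCC(=O)O)c3cc(O)ccc3O)c12
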